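**Retrosynthetic overview**
1. The side chain comes last. The muconic half ester is cut at its central C–C bond (Heck: acrylic acid + β-iodoacrylate) and at the C2–O acyl bond. The C2 oxygen comes from enolate hydroxylation of the parent lactone.
2. The ten-membered (5E)-lactone comes from a bicyclic 1-oxadecalin hemiketal carrying SiMe3 at C5. An oxidative, silicon-terminated Grob-type cleavage of the shared C1–C6 bond expands the six-membered ring to ten.
3. The hemiketal precursor comes from a chelation-controlled Mukaiyama aldol (C6–C7). The partners are the 3-silyl enol silane of cyclohexanone and (2R,3S)-2-(methoxymethoxy)-3-(silyloxy)hexanal.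
4. The enol silane comes from cyclohex-2-enone + Me3SiLi/Me3SiCl. The aldehyde comes from butanal + allyl methoxymethyl ether (syn-selective alkoxyallylboration), then ozonolysis.
5. Ring order: the carbocycle is bought, the tetrahydropyran hemiketal forms transiently, and both are then merged into the ten-membered lactone.

Assumption: lactone numbering (C1 = lactone carbonyl, C9 = propyl-bearing carbon) is used for all intermediates. In it the given SMILES reads 2R,5E,7R,8S,9S, with a 7,8-syn/8,9-syn triol array.

**Step 1**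
Reactants: 1 butanal; 2 allyl methoxymethyl ether
Product: 6 (3S,4S)-3-(methoxymethoxy)hept-1-en-4-ol, via allyllithium 3 (not isolated), via Z-allylborane 4 (not isolated), via borinic ester 5 (not isolated)
Conditions: 2, s-BuLi, THF, −78 °C; (+)-Ipc2BOMe, −78 °C; BF3·OEt2, then 1, −78 to 23 °C; NaOH, H2O2, H2O
Reagents that add atoms: none
Why: Brown asymmetric γ-alkoxyallylboration runs through a closed chair transition state, so the Z-allylborane gives the 8,9-syn relationship and the isopinocampheyl groups derived from (−)-α-pinene select the aldehyde face that gives 3S,4S (C8 and C9 of the target).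

**Step 2**
Reactants: 6 (3S,4S)-3-(methoxymethoxy)hept-1-en-4-ol
Product: 7 (3S,4S)-3-(methoxymethoxy)-4-(triethylsilyloxy)hept-1-ene
Conditions: Et3SiCl, imidazole, CH2Cl2, 0 °C
Reagents that add atoms: chlorotriethylsilane, CC[Si](Cl)(CC)CC
Why: Standard silyl ether formation masks the C9 hydroxyl with a non-chelating, fluoride-labile group and touches no stereocentre.

**Step 3**
Reactants: 7 (3S,4S)-3-(methoxymethoxy)-4-(triethylsilyloxy)hept-1-ene
Product: 9 (2R,3S)-2-(methoxymethoxy)-3-(triethylsilyloxy)hexanal, via secondary ozonide 8 (not isolated)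
Conditions: O3, CH2Cl2, −78 °C; PPh3, −78 to 23 °C
Reagents that add atoms: ozone, [O-][O+]=O
Why: Ozonolysis with neutral reductive work-up turns the vinyl group into the C7 aldehyde without epimerising the α-alkoxy centre (the descriptor changes to 2R only through priorities).

**Step 4**
Reactants: 10 cyclohex-2-en-1-one
Product: 12 rac-trimethyl{[3-(trimethylsilyl)cyclohex-1-en-1-yl]oxy}silane, via lithium enolate 11 (not isolated)
Conditions: Me3SiSiMe3, MeLi, THF–HMPA, 0 °C; 10, −78 °C; Me3SiCl, Et3N, −78 to 0 °C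
Reagents that add atoms: hexamethyldisilane, C[Si](C)(C)[Si](C)(C)C; chlorotrimethylsilane, C[Si](C)(C)Cl
Why: Conjugate addition of a silyl anion followed by O-silylation places SiMe3 at C5 and fixes the enolate regiochemistry at C1=C6, and the new C5 centre may be racemic because it is erased in step 7.

**Step 5**
Reactants: 9 (2R,3S)-2-(methoxymethoxy)-3-(triethylsilyloxy)hexanal; 12 rac-trimethyl{[3-(trimethylsilyl)cyclohex-1-en-1-yl]oxy}silane
Product: 13 (2R,3R)-2-[(1R,2S,3S)-1-hydroxy-2-(methoxymethoxy)-3-(triethylsilyloxy)hexyl]-3-(trimethylsilyl)cyclohexan-1-one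
Conditions: 9, MgBr2·OEt2 (3 equiv), CH2Cl2, −78 °C; rac-12 (2.5 equiv), −78 to −20 °C; aq NaHCO3
Reagents that add atoms: none
Why: In this chelation-controlled Mukaiyama aldol, MgBr2 ties the carbonyl to the α-OMOM oxygen so that attack opposite the C9 chain gives 7R (7,8-syn), attack anti to SiMe3 gives the 5,6-trans ketone, the open transition state draws the matched (R)-enantiomer from the excess of racemic 12, and any adduct of (S)-12 has the same 7R/5,6-trans pattern and converges in step 7.

**Step 6**
Reactants: 13 aldol adduct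
Product: 14 (2R,3R)-2-[(1R,2S,3S)-1,2-bis(methoxymethoxy)-3-(triethylsilyloxy)hexyl]-3-(trimethylsilyl)cyclohexan-1-one
Conditions: MOMCl, i-Pr2NEt, Bu4NI (cat.), CH2Cl2, 0 to 35 °C
Reagents that add atoms: chloromethyl methyl ether, COCCl
Why: O-alkylation with an α-chloro ether under a hindered amine base blocks the C7 hydroxyl without enolising the β-alkoxy ketone, so no stereocentre is affected.

**Step 7**
Reactants: 14 bis-MOM triethylsilyl ketone
Product: 18 (5E,7R,8R,9S)-7,8-bis(methoxymethoxy)-9-propylnon-5-en-9-olide, via hydroxy ketone 15 (not isolated), via hemiketal 16 (not isolated), via alkoxyiodane 17 (not isolated)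
Conditions: Et3N·3HF, MeCN, 23 °C; then (CF3)2CHOH, PhI(OAc)2 (1.1 equiv), −20 to 0 °C, dark
Reagents that add atoms: none
Why: Proposed new method: this is a silicon-terminated oxidative Grob-type ring expansion in which fluoride first frees the C9 hydroxyl, hydroxy ketone 15 closes reversibly to hemiketal 16 and its tertiary OH exchanges for acetate on trivalent iodine to give 17, two-electron departure of PhI and acetate from oxygen then pulls the C1–C6 σ-bond into the new lactone carbonyl (helped by the ring-oxygen lone pair) while the equatorial C5–SiMe3 bond, antiperiplanar to C1–C6 in the chair that also holds C7 equatorial, stabilises the charge growing at C6 (β-silicon effect) and is removed by fluoride, so that the six-membered carbocycle becomes the ten-membered lactone, the anti C4–C5–C6–C7 arrangement is transferred stereospecifically into the 5E alkene, and C1–C2 cleavage has no driving force because C2 is a plain CH2; the closest known reaction types are the Pb(OAc)4- or iodosylbenzene-induced fragmentation of γ-stannyl alcohols and hemiketals and the (NH4)2Ce(NO3)6 fragmentation of γ-silyl cycloalkanols.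

**Step 8**
Reactants: 18 bis-MOM lactone
Product: 20 (2R,5E,7R,8R,9S)-2-hydroxy-7,8-bis(methoxymethoxy)-9-propylnon-5-en-9-olide, via potassium enolate 19 (not isolated)
Conditions: KN(SiMe3)2, THF, −78 °C; 2-(phenylsulfonyl)-3-phenyloxaziridine, −78 °C; AcOH
Reagents that add atoms: 2-(phenylsulfonyl)-3-phenyloxaziridine, O=S(=O)(c1ccccc1)N1OC1c1ccccc1
Why: In this Davis enolate hydroxylation the enolate plane stands roughly perpendicular to the mean plane of the ten-membered ring, so the oxaziridine reaches only the outer face, which in the conformer fixed by the C9 propyl group and the C7/C8 ethers is expected to give 2R.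

**Step 9**
Reactants: 20 (2R)-hydroxy lactone; 21 (E)-3-iodoacrylic acid
Product: 22 (2R,5E,7R,8R,9S)-2-[(E)-3-iodoacryloyloxy]-7,8-bis(methoxymethoxy)-9-propylnon-5-en-9-olide
Conditions: 21, i-PrN=C=N-i-Pr, DMAP (10 mol %), CH2Cl2, 0 °C
Reagents that add atoms: none
Why: Steglich esterification acylates the only free hydroxyl at oxygen, so C2 keeps its configuration and the thermodynamically favoured E-iodoacrylate geometry is kept.

**Step 10**
Reactants: 22 iodoacrylate; 23 acrylic acid
Product: 24 (2E,4E)-6-{[(2R,5E,7R,8R,9S)-7,8-bis(methoxymethoxy)-1-oxo-9-propylnon-5-en-9-olid-2-yl]oxy}-6-oxohexa-2,4-dienoic acid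
Conditions: 23 (3 equiv), Pd(OAc)2 (5 mol %), AgOAc (1.2 equiv), DMF, 40 °C
Reagents that add atoms: none
Why: In this Mizoroki–Heck vinylation zerovalent palladium inserts into the electron-poor C–I bond with retention, syn carbopalladation of acrylic acid and syn β-hydride elimination give the new E alkene, and AgOAc removes iodide so that the reaction stays near neutral and neither C2 nor the ring alkene is disturbed.

**Step 11**
Reactants: 24 bis-MOM half ester
Product: 25 target, (2E,4E)-6-{[(2R,5E,7R,8S,9S)-7,8-dihydroxy-1-oxo-9-propylnon-5-en-9-olid-2-yl]oxy}-6-oxohexa-2,4-dienoic acid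
Conditions: CF3CO2H–H2O (9:1), 0 to 23 °C
Reagents that add atoms: none
Why: Acid hydrolysis cleaves both formaldehyde acetals, water traps the oxocarbenium ions so that no cyclic formal forms on the 7,8-diol, and the lactone, the ester and the dienoic acid survive with no stereocentre involved.

**Compound list**
1 | butanal | CCCC=O | starting material
2 | allyl methoxymethyl ether | C=CCOCOC | starting material
3 | (Z)-3-(methoxymethoxy)allyllithium | COCO/C=C\C[Li] | intermediate
4 | (Z)-[3-(methoxymethoxy)allyl]bis(isopinocampheyl)borane, Ipc from (−)-α-pinene | COCO/C=C\CB([C@H]1C[C@H]2C[C@@H]([C@@H]1C)C2(C)C)[C@H]1C[C@H]2C[C@@H]([C@@H]1C)C2(C)C | intermediate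
5 | bis(isopinocampheyl)borinic ester of 6 | CCC[C@H](OB([C@H]1C[C@H]2C[C@@H]([C@@H]1C)C2(C)C)[C@H]1C[C@H]2C[C@@H]([C@@H]1C)C2(C)C)[C@@H](OCOC)C=C | intermediate
6 | (3S,4S)-3-(methoxymethoxy)hept-1-en-4-ol | CCC[C@H](O)[C@@H](OCOC)C=C | intermediate
7 | (3S,4S)-3-(methoxymethoxy)-4-(triethylsilyloxy)hept-1-ene | CCC[C@H](O[Si](CC)(CC)CC)[C@@H](OCOC)C=C | intermediate
8 | secondary ozonide (1,2,4-trioxolane) of 7, epimers at the ring carbon | CCC[C@H](O[Si](CC)(CC)CC)[C@@H](OCOC)C1OCOO1 | intermediate
9 | (2R,3S)-2-(methoxymethoxy)-3-(triethylsilyloxy)hexanal | CCC[C@H](O[Si](CC)(CC)CC)[C@@H](OCOC)C=O | intermediate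
10 | cyclohex-2-en-1-one | O=C1C=CCCC1 | starting material
11 | lithium 3-(trimethylsilyl)cyclohex-1-en-1-olate, racemic | [Li]OC1=CC(CCC1)[Si](C)(C)C | intermediate
12 | rac-trimethyl{[3-(trimethylsilyl)cyclohex-1-en-1-yl]oxy}silane | C[Si](C)(C)OC1=CC(CCC1)[Si](C)(C)C | intermediate
13 | (2R,3R)-2-[(1R,2S,3S)-1-hydroxy-2-(methoxymethoxy)-3-(triethylsilyloxy)hexyl]-3-(trimethylsilyl)cyclohexan-1-one | CCC[C@H](O[Si](CC)(CC)CC)[C@@H](OCOC)[C@H](O)[C@@H]1C(=O)CCC[C@H]1[Si](C)(C)C | intermediate
14 | (2R,3R)-2-[(1R,2S,3S)-1,2-bis(methoxymethoxy)-3-(triethylsilyloxy)hexyl]-3-(trimethylsilyl)cyclohexan-1-one | CCC[C@H](O[Si](CC)(CC)CC)[C@@H](OCOC)[C@H](OCOC)[C@@H]1C(=O)CCC[C@H]1[Si](C)(C)C | intermediate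
15 | (2R,3R)-2-[(1R,2R,3S)-3-hydroxy-1,2-bis(methoxymethoxy)hexyl]-3-(trimethylsilyl)cyclohexan-1-one | CCC[C@H](O)[C@@H](OCOC)[C@H](OCOC)[C@@H]1C(=O)CCC[C@H]1[Si](C)(C)C | intermediate
16 | (2S,3R,4R,4aR,5R,8aS)-3,4-bis(methoxymethoxy)-2-propyl-5-(trimethylsilyl)octahydro-2H-chromen-8a-ol, trans-fused | CCC[C@@H]1O[C@@]2(O)CCC[C@@H]([Si](C)(C)C)[C@@H]2[C@@H](OCOC)[C@@H]1OCOC | intermediate
17 | acetoxy(phenyl)-λ3-iodanyl ether of 16 | CCC[C@@H]1O[C@@]2(OI(OC(C)=O)c3ccccc3)CCC[C@@H]([Si](C)(C)C)[C@@H]2[C@@H](OCOC)[C@@H]1OCOC | intermediate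
18 | (5E,7R,8R,9S)-7,8-bis(methoxymethoxy)-9-propylnon-5-en-9-olide | CCC[C@@H]1OC(=O)CCC/C=C/[C@@H](OCOC)[C@@H]1OCOC | intermediate
19 | potassium enolate of 18 | CCC[C@@H]1OC(O[K])=CCC/C=C/[C@@H](OCOC)[C@@H]1OCOC | intermediate
20 | (2R,5E,7R,8R,9S)-2-hydroxy-7,8-bis(methoxymethoxy)-9-propylnon-5-en-9-olide | CCC[C@@H]1OC(=O)[C@H](O)CC/C=C/[C@@H](OCOC)[C@@H]1OCOC | intermediate
21 | (E)-3-iodoacrylic acid | OC(=O)/C=C/I | starting material
22 | (E)-3-iodoacrylate of 20 | CCC[C@@H]1OC(=O)[C@H](OC(=O)/C=C/I)CC/C=C/[C@@H](OCOC)[C@@H]1OCOC | intermediate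
23 | acrylic acid | C=CC(=O)O | starting material
24 | 7,8-bis-MOM ether of the target | CCC[C@@H]1OC(=O)[C@H](OC(=O)/C=C/C=C/C(=O)O)CC/C=C/[C@@H](OCOC)[C@@H]1OCOC | intermediate
25 | CNP0476488.1, (2R,5E,7R,8S,9S) | CCC[C@@H]1OC(=O)[C@H](OC(=O)/C=C/C=C/C(=O)O)CC/C=C/[C@@H](O)[C@@H]1O | target

**Step count**
Total: 11 steps. Longest linear sequence: 10 steps (1, 2, 3, 5, 6, 7, 8, 9, 10, 11).

**Steps most likely to fail**

Step 7 (the new ring expansion). Three things could go wrong:
- The hemiketal may be poorly populated.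
- The iodane may react by a radical path and lose alkene geometry.
- The product alkene may be attacked by the oxidant.

The fallback sets out from 14 and comes back at 18, and every reaction in it is a known type. A silicon-directed Baeyer–Villiger oxidation (mCPBA, Na2HPO4, CH2Cl2) makes the secondary, β-silyl-activated C6 migrate with retention. This gives the 7-substituted 6-(trimethylsilyl)oxepan-2-one F1. Bu4NF in THF then removes the triethylsilyl ether and triggers the anti β-elimination of silicon and carboxylate. This gives (5E,7R,8R,9S)-9-hydroxy-7,8-bis(methoxymethoxy)dodec-5-enoic acid F2. Yamaguchi macrolactonisation (2,4,6-trichlorobenzoyl chloride, Et3N, then DMAP, toluene, high dilution) closes F2 to 18.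

Step 8 (facial selectivity at C2). The preferred face of the medium-ring enolate cannot be predicted with confidence. The fallback sets out from 18 and comes back at 22. If the oxidation gives mainly or partly the (2S)-2-hydroxy lactone F3, it is separated. It is then esterified with 21 under Mitsunobu conditions (PPh3, diisopropyl azodicarboxylate, THF, 0 °C). The SN2 inversion at the activated α-carbon delivers the same (2R)-ester 22. Both epimers are therefore funnelled into the route.

Step 10 (late Heck coupling). Three things could go wrong: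
- Palladium hydride may isomerise the ring alkene.
- C2 may epimerise.
- The polar acid may be hard to purify.

The fallback sets out from 20 and 21 and comes back at 25. The diene is built first on small molecules. Compound 21 and tert-butyl acrylate (C=CC(=O)OC(C)(C)C) react under Pd(OAc)2/AgOAc in DMF. This gives (2E,4E)-6-tert-butoxy-6-oxohexa-2,4-dienoic acid F4. Carbodiimide/DMAP coupling of F4 with 20 gives the tert-butyl muconate bis-MOM lactone F5. CF3CO2H–H2O then cleaves the tert-butyl ester and both MOM ethers in one operation to give 25.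

**Further compounds**
F1 | step 7 | 7-[(1S,2S,3S)-1,2-bis(methoxymethoxy)-3-(triethylsilyloxy)hexyl]-6-(trimethylsilyl)oxepan-2-one (C5–C9 configuration of 14 retained) | CCC[C@H](O[Si](CC)(CC)CC)[C@@H](OCOC)[C@H](OCOC)[C@@H]1OC(=O)CCC[C@H]1[Si](C)(C)C
F2 | step 7 | (5E,7R,8R,9S)-9-hydroxy-7,8-bis(methoxymethoxy)dodec-5-enoic acid | CCC[C@H](O)[C@@H](OCOC)[C@H](OCOC)/C=C/CCCC(=O)O
F3 | step 8 | (2S,5E,7R,8R,9S)-2-hydroxy-7,8-bis(methoxymethoxy)-9-propylnon-5-en-9-olide | CCC[C@@H]1OC(=O)[C@@H](O)CC/C=C/[C@@H](OCOC)[C@@H]1OCOC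
F4 | step 10 | (2E,4E)-6-tert-butoxy-6-oxohexa-2,4-dienoic acid | CC(C)(C)OC(=O)/C=C/C=C/C(=O)O
F5 | step 10 | tert-butyl ester of 24 | CCC[C@@H]1OC(=O)[C@H](OC(=O)/C=C/C=C/C(=O)OC(C)(C)C)CC/C=C/[C@@H](OCOC)[C@@H]1OCOC
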